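(The data are simulated for an exercise, noise included.)

- The vessel is closed, stirred and held at 70 °C; it holds substrate, 4.00 equiv of partner and 0.075 mol% of free catalyst, and we want its target at 3.0 min and the remedy that pays.

| flask | substrate | partner | free catalyst | temperature | remark | time |
|---|---|---|---|---|---|---|
| summer | 0.0010 M | 4 equiv | 0.075 mol% | 70 °C | the very flask that is asked about, followed so far |  |
| winter | 0.0010 M | 8 equiv | 0.075 mol% | 70 °C | run made earlier |  |
| flask | 0.0010 M | 4.00 equiv | 0.075 mol% | 70 °C |  | 3.0 min |

summer run (percent of the substrate charged)

| time / s | target / % | substrate / % |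
|---|---|---|
| 10.0 | 5.7 | 96.9 |
| 20.0 | 8.7 | 93.5 |
| 40.0 | 16.0 | 86.0 |
| 60.0 | 20.3 | 79.6 |
| 80.0 | 21.3 | 77.8 |
| 120 | 25.5 | 73.0 |

winter run (percent of the substrate charged)

| time / min | target / % | substrate / % |
|---|---|---|
| 0.200 | 5.6 | 93.6 |
| 0.667 | 18.9 | 82.5 |
| 1.00 | 23.3 | 75.3 |
| 1.50 | 32.5 | 68.3 |
| 2.50 | 37.6 | 62.6 |
| 3.00 | 39.3 | 61.9 |

(each reading ± 1 percentage point)

- target, in percent of the substrate first charged, at 3.0 min
- the remedy with the largest gain of target, or "none" below 2 percentage points (west / north-west / north-east / east / south-west / none)
- target present, with what was taken out counted in, in percent of the substrate first charged, after west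
- target present, with what was taken out counted in, in percent of the substrate first charged, after north-east

- west: at 3.0 min add free catalyst, 50.0 % of the amount charged, then wait 6.0 min
- north-west: at 3.0 min take out 90 % of the target then present, then wait 6.0 min
- north-east: change nothing and wait 6.0 min more
- east: at 3.0 min raise the temperature by 20 K, then wait 6.0 min
- south-west: at 3.0 min add partner, 100 % of the amount charged, then wait 6.0 min

- target taken out counts as made
- the analysis behind the earlier runs scatters by 1 percentage point, standard deviation
- the earlier runs do not show what temperature does; that part of a forecast is a guess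
- additions bring no volume worth counting

- In the summer run the target rose at 0.240 /min of the substrate charge over the first 40.0 s, then at 0.0712 /min up to 120 s, so the rate fell by a factor of 3.37.
- Taking the rate as proportional to the substrate fraction, the balance of substrate explains a factor of 1.17, which leaves a further fading by a factor of 2.88.
- Read as exponential, that fading has a fade time of 0.946 min; the same reckoning on the winter run, with doubled partner, gives 1.58 min, longer, so we tie the fading to partner.
- The summer start rate per unit of substrate, 0.367 /min, times the fade time gives 0.347, which we call the reach, the accumulated rate that the flask can spend on its substrate.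
- At 3.0 min, which is longer than the fade time, a share of 4.19 % of the reach is unspent, so we reckon 28.3 % of target, 29.3 % after north-east and 29.8 % after west. We pick south-west: the winter fade time is the longer one, 1.58 min against 0.946 min, so fresh partner should open a new reach.
- The forecast says 27 %, 27.5 % after west, 27.5 % after north-east, and picks north-west, on the ground that “Equilibrium fits better”; there our pick and the forecast differ.
- The flask gives 27.8 %, 28.7 % after west and 28.3 % after north-east; the best remedy is south-west, worth 17 percentage points, against 0.52 points for north-west.

    partner + free catalyst → catalyst intermediate A (k = 8300 /M/s, Ea = 37.0 kJ/mol)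
    substrate + catalyst intermediate A ⇌ catalyst intermediate B (K = 830 /M, k = 2.90 × 10⁵ /M/s, Ea = 21.0 kJ/mol, ΔH = −6.00 kJ/mol)
    catalyst intermediate B → free catalyst + target (k = 18.0 /s, Ea = 82.0 kJ/mol)
    partner → decomposed reagent (k = 0.0210 /s, Ea = 84.0 kJ/mol)
    free catalyst ⇌ dormant form (K = 2.60, k = 0.0300 /s, Ea = 83.0 kJ/mol, ΔH = −60.0 kJ/mol)
    (constants at 70 °C)

- At 3.00 min this flask holds 1.65 % of its partner charge beside 72.2 % of its substrate charge, and partner is the limiting reagent here, the charge that runs out first. The reach laid on that remaining substrate gives 21 points for south-west, against the 17 points found. Scaled to the neighbour flask with 0.045 mol% of free catalyst, the reach gives 18.1 % of target, and that flask holds 17.2 %.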